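## Analysis of the target

Serpyllin is 5-hydroxy-7,8-dimethoxy-2-(2,3,4-trimethoxyphenyl)-4H-chromen-4-one: a flavone in which the benzo ring A and the pyranone ring C make up the chromone, and ring B is a 2,3,4-trimethoxyphenyl group on C2. The molecule is planar and has no stereocenter, so the whole task is the placement of seven oxygens on the two benzene rings, four on ring A (O1, O5, O7, O8) and three contiguous ones on ring B. Five of them are methyl ethers and only the 5-oxygen is free; it is hydrogen-bonded to the C4 carbonyl, and this chelation is the one handle that distinguishes it from the other oxygens late in a synthesis. The sensitive points are: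
- the pyranone ring, which opens in hot alkali and, with a free 5-OH, can reclose on the other oxygen and so exchange the C6 and C8 substituents;
- the electron-rich rings, and any 5,8-dihydroxy intermediate, which oxidise easily;
- the five methyl ethers, which must survive any Lewis acid used.

The difficulty lies in ring A, which is substituted at every carbon except C6, so that a classical route has to acylate a 1,2,3,5-tetraoxygenated benzene at one defined position. The strategy rests on the sequence O1–C8a, C4–C4a, O–C5 on three neighbouring ring A carbons. A 3-alkoxybenzyne produces exactly this sequence when an oxygen nucleophile carrying its own acyl group adds to it: the oxygen goes to the aryne carbon remote from the alkoxy group and the acyl group to the carbon beside it. If C8 carries hydrogen at that stage, the aryne has a single directing methoxy group, and the 8-oxygen, which is para to the 5-OH, can be added afterwards.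

## Retrosynthetic reasoning

**18 to 17 (O8–CH3).** The last bond cut is the methyl–oxygen bond at C8. In hydroquinone 17 the 5-OH is chelated to the carbonyl and the 8-OH is not, so a single equivalent of methylating agent should find only O8. Cutting here keeps the one protecting-group question of the target to a difference in reactivity that the structure provides by itself.

**17 to 15 (C8–O).** The C8 oxygen is removed next. C8 is para to the 5-OH in 15 and is the only free para position, which is the requirement for an Elbs para-hydroxylation of the phenoxide. This cut is made on purpose before the ring assembly: an aryne carrying oxygens on both sides of the triple bond would have no regiochemical preference, whereas without O8 a single methoxy group directs.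

**15 to 14 (O5–CH3).** The free 5-OH is traced back to a methyl ether. The forward reaction is a chelation-controlled ether cleavage at the peri position, which leaves the other four methyl ethers alone. The gain is that 14 carries two like methoxy groups on ring A, so its ring A can come from the symmetrical phenol 1.

**14 to 7 and 11 (O1–C8a, C4a–C4, O1–C2).** Ring C is cut at three bonds, which separates the two-carbon aryne equivalent 7 from the C3 acid 11 that carries ring B. Forward, fluoride releases aryne 12 from 7 and the carboxylate of 11 adds through oxygen. The acyl group migrates to the neighbouring carbon to give ynone 13, and the phenoxide closes onto the alkyne. The cut is placed here because it is the only one that forms both ring A bonds to ring C in one operation, with the regiochemistry set by a substituent already present. The forward step must capture the aryne at the carbon remote from methoxy and must close 6-endo.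

**7 to 5, 2 and 1 (C–Si, O–S).** The silyl triflate is traced to phenol 1. The phenol oxygen becomes the triflate oxygen, and the C–Si bond is made by directed ortho-metalation of carbamate 2 at the position between the carbamate and a methoxy group, passing through 3 and 4 to 5. Cleavage of the carbamate to 6 and sulfonylation then give 7. Because 1 is symmetrical, the two positions flanked by carbamate and methoxy are equivalent.

**11 to 9 and 8 (C≡C, C–CO2H).** The propiolic acid is traced to aldehyde 8 by a Corey–Fuchs homologation. The dibromoalkene 9 gives acetylide 10, which is carboxylated. Ring B is thus taken intact from a commercial aldehyde and no bond of ring B has to be made.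

## Alternatives that were turned down

**Alternative 1:** one-carbon ring expansion of a benzofuran.
- Disconnection: C3 is removed from ring C (bonds C2–C3 and C3–C4), which leaves the silyl enol ether of a 2-arylbenzofuran-3-one, [4,6,7-trimethoxy-2-(2,3,4-trimethoxyphenyl)-1-benzofuran-3-yl]oxy(trimethyl)silane A2.
- Forward key step: dichlorocarbene, made from chloroform and KOtBu, adds to the C2=C3 bond of A2. The dichlorocyclopropane opens with loss of chloride and of the silyl group and gives 3-chloro-5,7,8-trimethoxy-2-(2,3,4-trimethoxyphenyl)-4H-chromen-4-one A1.
- For it: all four ring A oxygens are present from the start, so no late C–H oxidation is needed and no regiochemical question arises on ring A. On this point it is stronger than the chosen route, which depends on an Elbs oxidation of modest efficiency.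
- Against it: the carbene has to add to a tetrasubstituted double bond of A2 crowded by the ortho-methoxy group of ring B and the peri methoxy group. A1 also carries a chlorine at C3 that the target does not have, so a reductive dechlorination that spares the C2=C3 bond is needed, and after it the same selective 5-demethylation as in the chosen route. A2 must be built from a 1,2,3,5-tetraoxygenated benzene by regioselective acylation, which is the classical problem the analysis set out to avoid, and 2-arylbenzofuran-3-ones oxidise readily at C2.
- Comparison: the sequence through A2 and A1 is linear and at least as long. The chosen strategy joins two simple halves convergently, leaves no atom to be removed, and lets a methoxy group already in place decide the regiochemistry.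

**Alternative 2:** ring B grown from a cyclobutenone.
- Disconnection: ring B is cut at C5′–C6′ and C1′–C2′ into 4-chloro-2,3-dimethoxycyclobut-2-en-1-one A4 and the vinylstannane 5,7,8-trimethoxy-2-[(E)-2-(tributylstannyl)ethenyl]-4H-chromen-4-one A5.
- Forward key step: Pd2(dba)3 with tri(2-furyl)phosphine, a zerovalent palladium catalyst, couples A4 with A5 (C5′–C6′). The 4-alkenylcyclobutenone opens to a dienylketene, which closes by 6π-electrocyclisation (C1′–C2′) and tautomerises to 2-(2-hydroxy-3,4-dimethoxyphenyl)-5,7,8-trimethoxy-4H-chromen-4-one A3.
- For it: the contiguous 2′,3′,4′-oxygen pattern is set without any aromatic substitution, under neutral conditions, and the regiochemistry of ring B is unambiguous. In that respect it is as strong as the chosen route.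
- Against it: ring B is the cheapest part of the molecule and is available intact as aldehyde 8, so the key step is spent where there is no problem. A5 already contains the complete 5,7,8-trioxygenated chromone, so the real difficulty (ring A and ring C) is left unsolved. A3 needs methylation at O2′ as well as demethylation at O5, and A4 itself takes several steps from a squaric ester.
- Comparison: the step count through A4, A5 and A3 is far higher. The chosen strategy places its key step on rings A and C, where the difficulty lies.

**Alternative 3:** oxidative closure of ring C at C8a through an acylquinone.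
- Disconnection: the O1–C8a bond is cut, which leads to the hydroquinone β-diketone 1-(2,5-dihydroxy-4-methoxyphenyl)-3-(2,3,4-trimethoxyphenyl)propane-1,3-dione A7.
- Forward key step: Ag2O oxidises A7 to the acylquinone. The enol oxygen of the diketone adds to the quinone carbon that becomes C8a, and enolisation returns the aromatic ring as 5,8-dihydroxy-7-methoxy-2-(2,3,4-trimethoxyphenyl)-4H-chromen-4-one A6, which is the same structure as 17. The closure that has to be avoided is plain cyclodehydration of A7 through its ortho-hydroxyl, which would give the linear isomer 6-hydroxy-7-methoxy-2-(2,3,4-trimethoxyphenyl)-4H-chromen-4-one A8.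
- For it: ring C and the C8 oxygen arrive in one step and the Elbs oxidation is avoided. The route reaches the diol A6 one or two steps sooner than the chosen one, so on step economy and on the timing of the C8 oxygen it is the stronger plan.
- Against it: A8 forms from A7 with a trace of acid or on warming and needs no oxidant, so the wanted closure to A6 must outrun a reaction that is always available. The acylquinone is a strong oxidant and Michael acceptor open to intermolecular addition. A6, once formed, is an electron-rich hydroquinone that the acylquinone or Ag2O can oxidise further.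
- Comparison: the key step has little assurance of chemoselectivity, because A6 and A8 arise from the same diketone A7 by competing closures. The chosen strategy is longer at the end, but its ring-forming step has a clear regiochemical control element and its late oxidation is a classical reaction of 5-hydroxyflavones.

Key step: step 6

Remark on the chemistry: the phenol is carried through the lithiation as its N-isopropyl carbamate, because this carbamate leaves under a mild amine base that the electron-rich aryl–silicon bond should tolerate, whereas an N,N-dialkyl carbamate would need hydride or hot hydroxide.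

## Route

Step 1
Reactants: 1 3,5-dimethoxyphenol
Product: 2 3,5-dimethoxyphenyl N-isopropylcarbamate
Conditions: i-PrNCO (1.5 equiv), Et3N (0.2 equiv), CH2Cl2, rt
Reagents that add atoms: isopropyl isocyanate, CC(C)N=C=O
Why: Base-catalysed addition of the phenol O–H to the isocyanate (carbamoylation); the secondary carbamate is chosen because it can later be removed by elimination under a mild amine base.

Step 2
Reactants: 2 3,5-dimethoxyphenyl N-isopropylcarbamate
Product: 5 3,5-dimethoxy-2-(trimethylsilyl)phenyl N-isopropylcarbamate, via N-TBS carbamate 3 (not isolated), via N-TBS silylaryl carbamate 4 (not isolated)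
Conditions: TBSOTf (1.1 equiv), TMEDA, Et2O, 0 °C → rt; n-BuLi (2 equiv), TMEDA, −78 °C; TMSCl, −78 °C → rt; aq. NaHSO4
Reagents that add atoms: chlorotrimethylsilane, C[Si](C)(C)Cl; tert-butyldimethylsilyl triflate, CC(C)(C)[Si](C)(C)OS(=O)(=O)C(F)(F)F (its silyl group stays only in 3 and 4)
Why: Directed ortho-metalation: silylation on nitrogen makes the carbamate a tertiary, strongly coordinating director, and n-BuLi/TMEDA (one equivalent of which is used up by the TMEDA triflate salt formed in the silylation) removes the proton at C2, flanked by the carbamate and a methoxy group whose directing effects add. The aryllithium is silylated at −78 °C before a carbamoyl shift can begin, and the acidic work-up takes the silyl group off nitrogen.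

Step 3
Reactants: 5 3,5-dimethoxy-2-(trimethylsilyl)phenyl N-isopropylcarbamate
Product: 7 3,5-dimethoxy-2-(trimethylsilyl)phenyl trifluoromethanesulfonate, via silylphenol 6 (not isolated)
Conditions: DBU (1.5 equiv), Et2NH (1.2 equiv), MeCN, 40 °C; then PhNTf2 (1.5 equiv), rt
Reagents that add atoms: N-phenylbis(trifluoromethanesulfonimide), O=S(=O)(N(c1ccccc1)S(=O)(=O)C(F)(F)F)C(F)(F)F
Why: DBU removes the N–H proton and the carbamate fragments (E1cB) to the phenoxide of 6 and isopropyl isocyanate, which diethylamine traps as a urea. The phenoxide is then sulfonylated by PhNTf2 in the same flask, so the electron-rich silylphenol never meets acid.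

Step 4
Reactants: 8 2,3,4-trimethoxybenzaldehyde
Product: 9 1-(2,2-dibromoethenyl)-2,3,4-trimethoxybenzene
Conditions: CBr4 (2 equiv), PPh3 (4 equiv), CH2Cl2, 0 °C
Reagents that add atoms: carbon tetrabromide, BrC(Br)(Br)Br
Why: First stage of the Corey–Fuchs homologation: the dibromomethylene ylide formed from PPh3 and CBr4 olefinates the aldehyde in a Wittig-type reaction.

Step 5
Reactants: 9 1-(2,2-dibromoethenyl)-2,3,4-trimethoxybenzene
Product: 11 3-(2,3,4-trimethoxyphenyl)prop-2-ynoic acid, via lithium acetylide 10 (not isolated)
Conditions: n-BuLi (2.2 equiv), THF, −78 °C; CO2, −78 °C → rt; aq. HCl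
Reagents that add atoms: carbon dioxide, O=C=O
Why: Second stage of the Corey–Fuchs sequence: n-BuLi effects elimination and bromine–lithium exchange to acetylide 10, which is carboxylated by CO2; acidification releases the arylpropiolic acid.

Step 6
Reactants: 7 3,5-dimethoxy-2-(trimethylsilyl)phenyl trifluoromethanesulfonate; 11 3-(2,3,4-trimethoxyphenyl)prop-2-ynoic acid
Product: 14 5,7-dimethoxy-2-(2,3,4-trimethoxyphenyl)-4H-chromen-4-one, via 3,5-dimethoxybenzyne 12 (not isolated), via hydroxyaryl ynone 13 (not isolated)
Conditions: 7 (1.5 equiv), CsF (4 equiv), THF, 125 °C, sealed tube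
Reagents that add atoms: none
Why: CsF removes the trimethylsilyl group of 7 and triflate leaves, so aryne 12 forms slowly in the presence of the caesium carboxylate of 11. The methoxy group beside the triple bond distorts 12 so that the carboxylate oxygen adds at the aryne carbon remote from it (O1–C8a), which places the aryl anion on the carbon between the two oxygens, where induction stabilises it best. That anion attacks the adjacent ester carbonyl through a four-membered transition state and the ester C–O bond breaks, so the acyl group moves from oxygen to carbon (C4a–C4) and ynone 13 appears as its phenoxide. The phenoxide adds to the β-carbon of the ynone in a 6-endo-dig oxa-Michael closure (O1–C2), and the vinyl anion is protonated by the hydrogen fluoride equivalent left from the acid, which completes ring C of 14. The closest known reaction type is the fluoride-induced insertion of arynes into the C–O bond of carboxylic acids to give 2-hydroxyaryl ketones, which continues to chromones when the acid is an alkynoic acid. No stereocenter is formed. The step needs regioselective capture of the aryne, which the 3-methoxy group secures (the 5-methoxy group is para to the anionic carbon and has only a small opposing effect), and it needs acyl transfer to outrun protonation of the aryl anion, which is why the reaction is run hot and with an excess of 7. It also needs 6-endo rather than 5-exo closure, which the polarisation of the ynone towards its β-carbon favours.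

Step 7
Reactants: 14 5,7-dimethoxy-2-(2,3,4-trimethoxyphenyl)-4H-chromen-4-one
Product: 15 5-hydroxy-7-methoxy-2-(2,3,4-trimethoxyphenyl)-4H-chromen-4-one
Conditions: BCl3 (1.2 equiv), CH2Cl2, −78 → 0 °C; aq. HCl
Reagents that add atoms: none
Why: Chelation-controlled ether cleavage: BCl3 binds between the C4 carbonyl and the peri 5-methoxy oxygen in a six-membered chelate, and chloride removes that methyl group only. The reagent is kept near one equivalent and cold so that the trimethoxy array of ring B, which has no carbonyl to anchor boron, is left intact.

Step 8
Reactants: 15 5-hydroxy-7-methoxy-2-(2,3,4-trimethoxyphenyl)-4H-chromen-4-one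
Product: 17 5,8-dihydroxy-7-methoxy-2-(2,3,4-trimethoxyphenyl)-4H-chromen-4-one, via aryl sulfate 16 (not isolated)
Conditions: K2S2O8, aq. KOH, pyridine, 0 °C → rt; then aq. HCl, Na2SO3, 90 °C
Reagents that add atoms: potassium peroxodisulfate K2S2O8, [K+].[K+].[O-]S(=O)(=O)OOS(=O)(=O)[O-]
Why: Elbs persulfate oxidation: the 5-phenoxide attacks the peroxide oxygen through C8, its only free para position, to give aryl sulfate 16, and hot dilute acid hydrolyses the sulfate ester while sulfite protects the hydroquinone from oxidation. This is the classical conversion of 5-hydroxyflavones into 5,8-dihydroxyflavones; conversion is expected to be modest, with unreacted 15 recoverable.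

Step 9
Reactants: 17 5,8-dihydroxy-7-methoxy-2-(2,3,4-trimethoxyphenyl)-4H-chromen-4-one
Product: 18 serpyllin, 5-hydroxy-7,8-dimethoxy-2-(2,3,4-trimethoxyphenyl)-4H-chromen-4-one
Conditions: MeI (1.1 equiv), K2CO3 (1.1 equiv), acetone, rt, argon
Reagents that add atoms: iodomethane, CI
Why: Williamson O-methylation with one equivalent of base and MeI: the 8-OH is free, whereas the 5-OH is hydrogen-bonded to the C4 carbonyl and reacts far more slowly, so monomethylation at O8 should prevail. Argon and degassed solvent protect the hydroquinone from air.

## Compound list

1 | 3,5-dimethoxyphenol | COc1cc(O)cc(OC)c1 | starting material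
2 | 3,5-dimethoxyphenyl N-isopropylcarbamate | COc1cc(OC)cc(OC(=O)NC(C)C)c1 | intermediate
3 | 3,5-dimethoxyphenyl N-(tert-butyldimethylsilyl)-N-isopropylcarbamate | COc1cc(OC)cc(OC(=O)N(C(C)C)[Si](C)(C)C(C)(C)C)c1 | intermediate (not isolated)
4 | 3,5-dimethoxy-2-(trimethylsilyl)phenyl N-(tert-butyldimethylsilyl)-N-isopropylcarbamate | COc1cc(OC)c([Si](C)(C)C)c(OC(=O)N(C(C)C)[Si](C)(C)C(C)(C)C)c1 | intermediate (not isolated)
5 | 3,5-dimethoxy-2-(trimethylsilyl)phenyl N-isopropylcarbamate | COc1cc(OC)c([Si](C)(C)C)c(OC(=O)NC(C)C)c1 | intermediate
6 | 3,5-dimethoxy-2-(trimethylsilyl)phenol | COc1cc(OC)c([Si](C)(C)C)c(O)c1 | intermediate (not isolated)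
7 | 3,5-dimethoxy-2-(trimethylsilyl)phenyl trifluoromethanesulfonate | COc1cc(OC)c([Si](C)(C)C)c(OS(=O)(=O)C(F)(F)F)c1 | intermediate
8 | 2,3,4-trimethoxybenzaldehyde | COc1ccc(C=O)c(OC)c1OC | starting material
9 | 1-(2,2-dibromoethenyl)-2,3,4-trimethoxybenzene | COc1ccc(C=C(Br)Br)c(OC)c1OC | intermediate
10 | lithium (2,3,4-trimethoxyphenyl)acetylide | COc1ccc(C#C[Li])c(OC)c1OC | intermediate (not isolated)
11 | 3-(2,3,4-trimethoxyphenyl)prop-2-ynoic acid | COc1ccc(C#CC(=O)O)c(OC)c1OC | intermediate
12 | 3,5-dimethoxybenzyne | COC1=CC(OC)=CC#C1 | intermediate (not isolated)
13 | 1-(2-hydroxy-4,6-dimethoxyphenyl)-3-(2,3,4-trimethoxyphenyl)prop-2-yn-1-one | COc1cc(O)c(C(=O)C#Cc2ccc(OC)c(OC)c2OC)c(OC)c1 | intermediate (not isolated)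
14 | 5,7-dimethoxy-2-(2,3,4-trimethoxyphenyl)-4H-chromen-4-one | COc1cc(OC)c2c(c1)oc(-c1ccc(OC)c(OC)c1OC)cc2=O | intermediate
15 | 5-hydroxy-7-methoxy-2-(2,3,4-trimethoxyphenyl)-4H-chromen-4-one | COc1cc(O)c2c(c1)oc(-c1ccc(OC)c(OC)c1OC)cc2=O | intermediate
16 | potassium 5-hydroxy-7-methoxy-4-oxo-2-(2,3,4-trimethoxyphenyl)-4H-chromen-8-yl sulfate | COc1ccc(-c2cc(=O)c3c(O)cc(OC)c(OS(=O)(=O)[O-])c3o2)c(OC)c1OC.[K+] | intermediate (not isolated)
17 | 5,8-dihydroxy-7-methoxy-2-(2,3,4-trimethoxyphenyl)-4H-chromen-4-one | COc1ccc(-c2cc(=O)c3c(O)cc(OC)c(O)c3o2)c(OC)c1OC | intermediate
18 | serpyllin, 5-hydroxy-7,8-dimethoxy-2-(2,3,4-trimethoxyphenyl)-4H-chromen-4-one | COc1ccc(-c2cc(=O)c3c(O)cc(OC)c(OC)c3o2)c(OC)c1OC | target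

## Step count and least certain steps

Total step count: 9. Longest linear sequence: 7 steps (steps 1, 2, 3, 6, 7, 8 and 9); the acid 11 is made in a two-step branch (steps 4 and 5).

**Step 6 (key step).** Four processes can divert it:
- protonation of the aryl anion before the acyl group has moved, which stops the sequence at the aryl ester stage;
- conjugate closure of the aryl anion onto the alkyne in place of attack at the carbonyl;
- loss of CO2 from the propiolate at 125 °C;
- 5-exo closure of the phenoxide onto the ynone.

The last three all come from the alkyne. The fallback therefore keeps the aryne insertion but uses an alkene and adds an oxidation. It sets out from 8 and 7. Knoevenagel–Doebner condensation of 8 with malonic acid (pyridine, piperidine, 90 °C) would give (E)-3-(2,3,4-trimethoxyphenyl)prop-2-enoic acid F1. Treatment of F1 with 7 and CsF in THF at 125 °C should give, by the same C–O insertion, (E)-1-(2-hydroxy-4,6-dimethoxyphenyl)-3-(2,3,4-trimethoxyphenyl)prop-2-en-1-one F2, whose phenoxide can only close 6-endo-trig to racemic 5,7-dimethoxy-2-(2,3,4-trimethoxyphenyl)chroman-4-one F3. Heating F3, together with any F2 left, with catalytic I2 in DMSO at 130 °C would dehydrogenate it. The fallback comes back to the route at 14. It does not cure protonation of the aryl anion, which would have to be met by using the preformed caesium salt of the acid.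

**Step 8.** Sulfation at C8 may be slow and incomplete, because the 5-phenoxide is a weak nucleophile conjugated with the carbonyl. Persulfate may also decompose to radicals that degrade the electron-rich rings, and the hydroquinone product may oxidise in the alkaline medium. The fallback sets out from 14 and replaces oxidation by halogenation and substitution. NBS in DMF at 0 °C should brominate C8, the ring A position between the 7-methoxy group and the ring oxygen and para to the 5-methoxy group, to give 8-bromo-5,7-dimethoxy-2-(2,3,4-trimethoxyphenyl)-4H-chromen-4-one F4. Methoxylation with NaOMe and CuBr in DMF–MeOH at 110 °C would give 5,7,8-trimethoxy-2-(2,3,4-trimethoxyphenyl)-4H-chromen-4-one F5; the 5-oxygen is still methylated at this point, so a ring-opened intermediate can only reclose to the same chromone. BCl3 in CH2Cl2, as in step 7, would then cleave the chelated 5-methyl ether only. The fallback comes back at 18 and also avoids the air-sensitive hydroquinone of step 9.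

**Step 2.** Deprotonation may take place at C4, between the two methoxy groups, instead of beside the carbamate, or the carbamoyl group may migrate to carbon if the aryllithium warms before it is silylated. In step 3 the very electron-rich arylsilane could in addition lose silicon by ipso-protonation. The fallback sets out from 1 and makes the C–Si bond by silyl migration instead of by metalation. Ortho-bromination with NBS and catalytic i-Pr2NH in CH2Cl2 would give 2-bromo-3,5-dimethoxyphenol F6. Silylation with hexamethyldisilazane would give (2-bromo-3,5-dimethoxyphenoxy)trimethylsilane F7. Treatment with n-BuLi in THF at −78 °C would cause bromine–lithium exchange and a 1,3 shift of silicon from oxygen to carbon (retro-Brook rearrangement), and the resulting lithium phenoxide would be quenched with Tf2O. The fallback comes back at 7 and bypasses steps 1 to 3.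

**Step 5.** Excess n-BuLi may metalate the ring beside a methoxy group, and trapping of the acetylide by CO2 may be incomplete. The fallback sets out from 8 and avoids organolithium reagents. Ohira–Bestmann homologation (dimethyl (1-diazo-2-oxopropyl)phosphonate, K2CO3, MeOH, rt) would give 1-ethynyl-2,3,4-trimethoxybenzene F8, and C–H carboxylation of the terminal alkyne (CO2 at 1 atm, Cs2CO3, catalytic AgI, DMF, 50 °C; then aq. HCl) would give the acid. The fallback comes back at 11.

## Further compounds

F1 | step 6 | (E)-3-(2,3,4-trimethoxyphenyl)prop-2-enoic acid | COc1ccc(/C=C/C(=O)O)c(OC)c1OC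
F2 | step 6 | (E)-1-(2-hydroxy-4,6-dimethoxyphenyl)-3-(2,3,4-trimethoxyphenyl)prop-2-en-1-one | COc1cc(O)c(C(=O)/C=C/c2ccc(OC)c(OC)c2OC)c(OC)c1
F3 | step 6 | racemic 5,7-dimethoxy-2-(2,3,4-trimethoxyphenyl)chroman-4-one | COc1cc(OC)c2c(c1)OC(c1ccc(OC)c(OC)c1OC)CC2=O
F4 | step 8 | 8-bromo-5,7-dimethoxy-2-(2,3,4-trimethoxyphenyl)-4H-chromen-4-one | COc1ccc(-c2cc(=O)c3c(OC)cc(OC)c(Br)c3o2)c(OC)c1OC
F5 | step 8 | 5,7,8-trimethoxy-2-(2,3,4-trimethoxyphenyl)-4H-chromen-4-one | COc1ccc(-c2cc(=O)c3c(OC)cc(OC)c(OC)c3o2)c(OC)c1OC
F6 | step 2 | 2-bromo-3,5-dimethoxyphenol | COc1cc(O)c(Br)c(OC)c1
F7 | step 2 | (2-bromo-3,5-dimethoxyphenoxy)trimethylsilane | COc1cc(O[Si](C)(C)C)c(Br)c(OC)c1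
F8 | step 5 | 1-ethynyl-2,3,4-trimethoxybenzene | COc1ccc(C#C)c(OC)c1OC
A1 | alternative 1 | 3-chloro-5,7,8-trimethoxy-2-(2,3,4-trimethoxyphenyl)-4H-chromen-4-one | COc1ccc(-c2oc3c(OC)c(OC)cc(OC)c3c(=O)c2Cl)c(OC)c1OC
A2 | alternative 1 | [4,6,7-trimethoxy-2-(2,3,4-trimethoxyphenyl)-1-benzofuran-3-yl]oxy(trimethyl)silane | COc1ccc(-c2oc3c(OC)c(OC)cc(OC)c3c2O[Si](C)(C)C)c(OC)c1OC
A3 | alternative 2 | 2-(2-hydroxy-3,4-dimethoxyphenyl)-5,7,8-trimethoxy-4H-chromen-4-one | COc1ccc(-c2cc(=O)c3c(OC)cc(OC)c(OC)c3o2)c(O)c1OC
A4 | alternative 2 | 4-chloro-2,3-dimethoxycyclobut-2-en-1-one (racemic) | COC1=C(OC)C(Cl)C1=O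
A5 | alternative 2 | 5,7,8-trimethoxy-2-[(E)-2-(tributylstannyl)ethenyl]-4H-chromen-4-one | COc1cc(OC)c2c(=O)cc(/C=C/[Sn](CCCC)(CCCC)CCCC)oc2c1OC
A6 | alternative 3 | 5,8-dihydroxy-7-methoxy-2-(2,3,4-trimethoxyphenyl)-4H-chromen-4-one | COc1ccc(-c2cc(=O)c3c(O)cc(OC)c(O)c3o2)c(OC)c1OC
A7 | alternative 3 | 1-(2,5-dihydroxy-4-methoxyphenyl)-3-(2,3,4-trimethoxyphenyl)propane-1,3-dione | COc1cc(O)c(C(=O)CC(=O)c2ccc(OC)c(OC)c2OC)cc1O
A8 | alternative 3 | 6-hydroxy-7-methoxy-2-(2,3,4-trimethoxyphenyl)-4H-chromen-4-one | COc1ccc(-c2cc(=O)c3cc(O)c(OC)cc3o2)c(OC)c1OC
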